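**Retrosynthetic overview**

1. The C3 ester and all protecting groups come off or go on last; what remains is the cis-fused bicyclic core carrying the C11–C15 side chain.
2. Enabling feature: in ring B (C5–C6–C7–C8–C9–C10) the bonds C8–C9 and C5–C10 flank the C9–C10 edge, C10 is the ring-fusion carbon that also carries C1, and ring-A atoms C1–C4 link C10 to C5. With the ring-B alkene at C6=C7 (one position from the target's C7=C8) and a ketone at C1, ring B is the retron of an intramolecular Diels–Alder reaction: diene C5=C6–C7=C8, dienophile C9=C10–C1=O, tether C1–C4.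
3. Key disconnections: C8–C9 and C5–C10 (cycloaddition of an acyclic trienone, closing rings A and B together and setting C5, C8, C9, C10); C9=C10 (aldol condensation with the C9 aldehyde from (S)-citronellic acid, which supplies C11–C15 and C13); C2–C3 (L-proline aldol of 1-hydroxybutan-2-one with a 2,2-dimethyl dienal, setting the two oxygen-bearing centres that steer the cycloaddition).
4. Ring order: a temporary dioxolane on O2/O3 first, then rings A and B in one operation. Afterwards the C1 ketone is removed, the alkene is moved to C7=C8, the dioxolane is opened and the C3 ester installed.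

Key step: step 10

Remark: as written, the SMILES places H-5 and the C10 methyl on the same face (cis-fused decalin), the C9 side chain on that face too and both ring-A oxygens on the opposite face; labdane numbering is used below and β means the face of the C10 methyl.

Step 1
Reactants: 1 (E)-1-bromobut-2-ene; 2 triethyl phosphite
Product: 3 diethyl [(2E)-but-2-en-1-yl]phosphonate
Conditions: neat, 130 °C, EtBr distilled off
Reagents that add atoms: none
Why: Michaelis–Arbuzov reaction (SN2 attack of phosphorus on the primary allylic bromide, then dealkylation by bromide), which does not touch the E double bond.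

Step 2
Reactants: 3 diethyl [(2E)-but-2-en-1-yl]phosphonate; 4 3-hydroxy-2,2-dimethylpropanal
Product: 6 (3E,5E)-2,2-dimethylhepta-3,5-dien-1-ol, via lithiated phosphonate 5 (not isolated)
Conditions: 3 (2.2 equiv), n-BuLi, THF–DMPU, −78 °C; then 4 (freshly cracked monomer), −78 → 50 °C
Reagents that add atoms: none
Why: Horner–Wadsworth–Emmons olefination with an allylic phosphonate anion, which should add through its α-carbon to the non-enolisable aldehyde and eliminate to the new E alkene while the crotyl E geometry is kept, the second equivalent of anion taking up the hydroxyl proton.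

Step 3
Reactants: 6 (3E,5E)-2,2-dimethylhepta-3,5-dien-1-ol
Product: 7 (3E,5E)-2,2-dimethylhepta-3,5-dienal
Conditions: Dess–Martin periodinane, CH2Cl2, 0 °C → rt
Reagents that add atoms: none
Why: Dess–Martin oxidation of a primary neopentyl alcohol; the aldehyde has no α-hydrogen, so the diene cannot move into conjugation.

Step 4
Reactants: 7 (3E,5E)-2,2-dimethylhepta-3,5-dienal; 8 1-hydroxybutan-2-one
Product: 9 (4S,5S,7E,9E)-4,5-dihydroxy-6,6-dimethylundeca-7,9-dien-3-one
Conditions: L-proline (30 mol%), 8 in excess, DMSO, rt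
Reagents that add atoms: none
Why: proline-catalysed direct asymmetric aldol reaction of an α-hydroxy ketone (enamine catalysis), in which the hydroxylated enamine of 8 should add to the α-branched, non-enolisable aldehyde through the hydrogen-bonded chair-like transition state of L-proline and set both carbinol centres as the anti (4S,5S) diol.

Step 5
Reactants: 9 (4S,5S,7E,9E)-4,5-dihydroxy-6,6-dimethylundeca-7,9-dien-3-one
Product: 10 1-[(4S,5S)-2,2-dimethyl-5-[(3E,5E)-2-methylhepta-3,5-dien-2-yl]-1,3-dioxolan-4-yl]propan-1-one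
Conditions: 2,2-dimethoxypropane, PPTS (cat.), CH2Cl2, rt
Reagents that add atoms: 2,2-dimethoxypropane COC(C)(C)OC
Why: acid-catalysed transketalisation of the anti diol to the cis-dioxolane, mild enough to leave the centre next to the ketone and the diene untouched.

Step 6
Reactants: 11 (S)-citronellic acid
Product: 12 2-(trimethylsilyl)ethyl (3S)-3,7-dimethyloct-6-enoate
Conditions: 2-(trimethylsilyl)ethanol, DCC, DMAP (cat.), CH2Cl2, 0 °C → rt
Reagents that add atoms: 2-(trimethylsilyl)ethanol C[Si](C)(C)CCO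
Why: Steglich esterification, with the remote stereocentre untouched.

Step 7
Reactants: 12 2-(trimethylsilyl)ethyl (3S)-3,7-dimethyloct-6-enoate
Product: 14 2-(trimethylsilyl)ethyl (3S)-3-methyl-6-oxohexanoate, via secondary ozonide 13 (not isolated)
Conditions: O3, CH2Cl2, −78 °C; then PPh3, −78 °C → rt
Reagents that add atoms: ozone [O-][O+]=O
Why: ozonolysis of the electron-rich trisubstituted alkene with reductive work-up, to which the silylethyl ester and the stereocentre are inert.

Step 8
Reactants: 10 1-[(4S,5S)-2,2-dimethyl-5-[(3E,5E)-2-methylhepta-3,5-dien-2-yl]-1,3-dioxolan-4-yl]propan-1-one; 14 2-(trimethylsilyl)ethyl (3S)-3-methyl-6-oxohexanoate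
Product: 16 2-(trimethylsilyl)ethyl (3S)-8-[(4S,5S)-2,2-dimethyl-5-[(3E,5E)-2-methylhepta-3,5-dien-2-yl]-1,3-dioxolan-4-yl]-6-hydroxy-3,7-dimethyl-8-oxooctanoate, via lithium enolate 15 (not isolated)
Conditions: LiN(i-Pr)2, THF, −78 °C; then 14, −78 °C; aq. NH4Cl
Reagents that add atoms: none
Why: directed aldol addition after kinetic deprotonation on the unhindered CH2 of the ethyl ketone (not at the dioxolane CH), the aldehyde reacting faster than the ester; the two new centres are erased in step 9, so their configuration does not matter.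

Step 9
Reactants: 16 2-(trimethylsilyl)ethyl (3S)-8-[(4S,5S)-2,2-dimethyl-5-[(3E,5E)-2-methylhepta-3,5-dien-2-yl]-1,3-dioxolan-4-yl]-6-hydroxy-3,7-dimethyl-8-oxooctanoate
Product: 18 2-(trimethylsilyl)ethyl (3S,6E)-8-[(4S,5S)-2,2-dimethyl-5-[(3E,5E)-2-methylhepta-3,5-dien-2-yl]-1,3-dioxolan-4-yl]-3,7-dimethyl-8-oxooct-6-enoate, via mesylate 17 (not isolated)
Conditions: MsCl, Et3N, CH2Cl2, 0 °C; then DBU, 0 °C, short reaction time
Reagents that add atoms: none
Why: mesylation and E1cB elimination (completion of the aldol condensation), in which both aldol diastereomers should converge on the thermodynamically preferred E-trisubstituted enone, the brief cold base treatment limiting epimerisation at the dioxolane carbon next to the ketone.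

Step 10
Reactants: 18 2-(trimethylsilyl)ethyl (3S,6E)-8-[(4S,5S)-2,2-dimethyl-5-[(3E,5E)-2-methylhepta-3,5-dien-2-yl]-1,3-dioxolan-4-yl]-3,7-dimethyl-8-oxooct-6-enoate
Product: 19 2-(trimethylsilyl)ethyl (13S)-2α,3α-(isopropylidenedioxy)-1-oxo-5β-labd-6-en-15-oate (cis-fused; 8α-methyl, 9α-H, 10β-methyl)
Conditions: Me2AlCl (2 equiv), CH2Cl2, −78 → −20 °C; aq. potassium sodium tartrate
Reagents that add atoms: none
Why: Lewis-acid-promoted, concerted but asynchronous intramolecular [4+2] cycloaddition in which the (E,E)-diene C5=C6–C7=C8 adds suprafacially to the aluminium-activated (E)-enone C9=C10–C1=O, forming C5–C10 and C8–C9 in one event. The closest known reaction type is the Lewis-acid-catalysed intramolecular Diels–Alder reaction of 1,7,9-decatrien-3-ones, which close with the tether carbonyl endo to give cis-fused octalones. Ring A closes as a six-membered carbocycle through the C5–C10 bond with the four-atom tether C1–C4 folded chair-like under the diene (tether endo, enone s-cis), and ring B is the cyclohexene created by the cycloaddition itself, with its alkene at C6=C7. The C9/C10 relationship (side chain cis to the C10 methyl) follows from the E-enone geometry, the C5/C8 relationship from the E,E-diene, the cis ring fusion (H-5 cis to the C10 methyl) from the endo orientation of the C1 carbonyl, and the absolute sense from the dioxolane: in the chair-like tether the C2 oxygen must lie pseudo-equatorial, in the plane of the C1 carbonyl where the Lewis acid can bridge both oxygens, because the other fold would put it 1,3-diaxial to both the C10 methyl and the axial C4 methyl. The step needs endo over exo closure and one face of the dienophile; the first should be secured by the tether carbonyl under Lewis acid activation at low temperature, the second by the cis-dioxolane together with the C4 gem-dimethyl group.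

Step 11
Reactants: 19 2-(trimethylsilyl)ethyl (13S)-2α,3α-(isopropylidenedioxy)-1-oxo-5β-labd-6-en-15-oate
Product: 20 2-(trimethylsilyl)ethyl (13S)-1-hydroxy-2α,3α-(isopropylidenedioxy)-5β-labd-6-en-15-oate (either C1 epimer)
Conditions: NaBH4, MeOH–THF, 0 °C → rt
Reagents that add atoms: none
Why: hydride reduction of the hindered ketone, which leaves the ester alone; the new carbinol centre is removed in step 13.

Step 12
Reactants: 20 2-(trimethylsilyl)ethyl (13S)-1-hydroxy-2α,3α-(isopropylidenedioxy)-5β-labd-6-en-15-oate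
Product: 22 O-C1 S-methyl dithiocarbonate of 20, via sodium xanthate 21 (not isolated)
Conditions: NaH, imidazole (cat.), THF, 0 °C → rt; CS2; then MeI
Reagents that add atoms: carbon disulfide S=C=S; iodomethane CI
Why: xanthate formation (first half of the Barton–McCombie deoxygenation), safe under alkoxide conditions because the acetonide carries no group that can migrate.

Step 13
Reactants: 22 O-C1 S-methyl dithiocarbonate of 20
Product: 23 2-(trimethylsilyl)ethyl (13S)-2α,3α-(isopropylidenedioxy)-5β-labd-6-en-15-oate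
Conditions: Bu3SnH, AIBN (cat.), toluene, 100 °C
Reagents that add atoms: none
Why: Barton–McCombie radical deoxygenation, in which the secondary C1 radical is reduced by the tin hydride faster than it can fragment the neighbouring dioxolane C–O bond or cyclise onto C6=C7.

Step 14
Reactants: 23 2-(trimethylsilyl)ethyl (13S)-2α,3α-(isopropylidenedioxy)-5β-labd-6-en-15-oate
Product: 24 2-(trimethylsilyl)ethyl (13S)-2α,3α-(isopropylidenedioxy)-5β-labd-7-en-15-oate
Conditions: RuHCl(CO)(PPh3)3 (5 mol%), toluene, 100 °C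
Reagents that add atoms: none
Why: metal-hydride-catalysed positional alkene isomerisation (hydrometalation, β-hydride elimination): ruthenium should add at C7, away from C5 which is flanked by two quaternary carbons, and eliminate toward C8–H to give the trisubstituted C7=C8 alkene, further migration needing insertion into a trisubstituted alkene; only the temporary C8 centre is erased.

Step 15
Reactants: 24 2-(trimethylsilyl)ethyl (13S)-2α,3α-(isopropylidenedioxy)-5β-labd-7-en-15-oate
Product: 25 2-(trimethylsilyl)ethyl (13S)-2α,3α-dihydroxy-5β-labd-7-en-15-oate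
Conditions: AcOH–H2O–THF (3:1:1), 45 °C
Reagents that add atoms: none
Why: acid hydrolysis of the cis-fused acetonide under conditions that spare the silylethyl ester and the trisubstituted alkene.

Step 16
Reactants: 25 2-(trimethylsilyl)ethyl (13S)-2α,3α-dihydroxy-5β-labd-7-en-15-oate
Product: 27 2-(trimethylsilyl)ethyl (13S)-3α-hydroxy-2α-(4-methoxybenzyloxy)-5β-labd-7-en-15-oate, via stannylene acetal 26 (not isolated)
Conditions: Bu2SnO, toluene, reflux (Dean–Stark); then 4-MeOC6H4CH2Cl, Bu4NI, 90 °C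
Reagents that add atoms: 4-methoxybenzyl chloride COc1ccc(CCl)cc1
Why: stannylene-acetal-mediated regioselective O-alkylation of a cis-1,2-diol, which should alkylate the equatorial, unhindered C2 oxygen and leave the axial, neopentyl C3 hydroxyl free.

Step 17
Reactants: 28 (S)-2-hydroxy-2-methylbutanoic acid
Product: 30 (2S)-2-methyl-2-(triethylsilyloxy)butanoyl chloride, via bis(triethylsilyl) derivative 29 (not isolated)
Conditions: Et3SiCl, imidazole, DMF, rt; then (COCl)2, DMF (cat.), CH2Cl2, 0 °C → rt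
Reagents that add atoms: chlorotriethylsilane CC[Si](Cl)(CC)CC; oxalyl chloride ClC(=O)C(Cl)=O
Why: persilylation followed by conversion of the silyl ester into the acid chloride under neutral conditions, which the tertiary silyl ether survives and under which the quaternary stereocentre cannot epimerise.

Step 18
Reactants: 27 2-(trimethylsilyl)ethyl (13S)-3α-hydroxy-2α-(4-methoxybenzyloxy)-5β-labd-7-en-15-oate; 30 (2S)-2-methyl-2-(triethylsilyloxy)butanoyl chloride
Product: 32 2-(trimethylsilyl)ethyl (13S)-2α-(4-methoxybenzyloxy)-3α-[(2S)-2-methyl-2-(triethylsilyloxy)butanoyloxy]-5β-labd-7-en-15-oate, via sodium alkoxide 31 (not isolated)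
Conditions: NaN(SiMe3)2, THF, −78 °C; then 30, −78 → 0 °C
Reagents that add atoms: none
Why: acylation of a preformed hindered alkoxide by an acid chloride (nucleophilic acyl substitution); 30 has no α-hydrogen and so cannot form a ketene, the C2 oxygen is a benzyl-type ether so nothing can migrate, and alkoxide formation outruns ester enolisation at −78 °C.

Step 19
Reactants: 32 2-(trimethylsilyl)ethyl (13S)-2α-(4-methoxybenzyloxy)-3α-[(2S)-2-methyl-2-(triethylsilyloxy)butanoyloxy]-5β-labd-7-en-15-oate
Product: 33 (13S)-3α-[(2S)-2-hydroxy-2-methylbutanoyloxy]-2α-(4-methoxybenzyloxy)-5β-labd-7-en-15-oic acid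
Conditions: Bu4NF, THF, 0 °C → rt; aq. NH4Cl
Reagents that add atoms: none
Why: fluoride-induced fragmentation of the 2-(trimethylsilyl)ethyl ester and desilylation of the tertiary ether, carried out while the C2 hydroxyl is still protected so that the C3 ester cannot migrate.

Step 20
Reactants: 33 (13S)-3α-[(2S)-2-hydroxy-2-methylbutanoyloxy]-2α-(4-methoxybenzyloxy)-5β-labd-7-en-15-oic acid
Product: 34 (13S)-2α-hydroxy-3α-[(2S)-2-hydroxy-2-methylbutanoyloxy]-5β-labd-7-en-15-oic acid (CNP0305549.1)
Conditions: DDQ, CH2Cl2–pH 7 buffer, 0 °C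
Reagents that add atoms: none
Why: oxidative cleavage of the 4-methoxybenzyl ether by DDQ under buffered, neutral conditions, under which the cis 2-hydroxy-3-acyloxy array should not equilibrate by acyl migration.

**Compound list**

1 | (E)-1-bromobut-2-ene (crotyl bromide) | C/C=C/CBr | starting material
2 | triethyl phosphite | CCOP(OCC)OCC | starting material
3 | diethyl [(2E)-but-2-en-1-yl]phosphonate | C/C=C/CP(=O)(OCC)OCC | intermediate
4 | 3-hydroxy-2,2-dimethylpropanal | OCC(C)(C)C=O | starting material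
5 | lithium salt of the α-carbanion of 3 | [Li+].C/C=C/[CH-]P(=O)(OCC)OCC | intermediate
6 | (3E,5E)-2,2-dimethylhepta-3,5-dien-1-ol | OCC(C)(C)/C=C/C=C/C | intermediate
7 | (3E,5E)-2,2-dimethylhepta-3,5-dienal | O=CC(C)(C)/C=C/C=C/C | intermediate
8 | 1-hydroxybutan-2-one | CCC(=O)CO | starting material
9 | (4S,5S,7E,9E)-4,5-dihydroxy-6,6-dimethylundeca-7,9-dien-3-one | CCC(=O)[C@@H](O)[C@@H](O)C(C)(C)/C=C/C=C/C | intermediate
10 | 1-[(4S,5S)-2,2-dimethyl-5-[(3E,5E)-2-methylhepta-3,5-dien-2-yl]-1,3-dioxolan-4-yl]propan-1-one | CC1(C)O[C@H]([C@H](O1)C(=O)CC)C(C)(C)/C=C/C=C/C | intermediate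
11 | (S)-citronellic acid, (3S)-3,7-dimethyloct-6-enoic acid | CC(C)=CCC[C@H](C)CC(=O)O | starting material
12 | 2-(trimethylsilyl)ethyl (3S)-3,7-dimethyloct-6-enoate | CC(C)=CCC[C@H](C)CC(=O)OCC[Si](C)(C)C | intermediate
13 | secondary ozonide of 12 (3,3-dimethyl-1,2,4-trioxolane, ring CH unspecified) | CC1(C)OOC(CC[C@H](C)CC(=O)OCC[Si](C)(C)C)O1 | intermediate
14 | 2-(trimethylsilyl)ethyl (3S)-3-methyl-6-oxohexanoate | O=CCC[C@H](C)CC(=O)OCC[Si](C)(C)C | intermediate
15 | lithium enolate of 10 (ethyl side, enolate geometry unspecified) | [Li+].CC1(C)O[C@H]([C@H](O1)C([O-])=CC)C(C)(C)/C=C/C=C/C | intermediate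
16 | 2-(trimethylsilyl)ethyl (3S)-8-[(4S,5S)-2,2-dimethyl-5-[(3E,5E)-2-methylhepta-3,5-dien-2-yl]-1,3-dioxolan-4-yl]-6-hydroxy-3,7-dimethyl-8-oxooctanoate (C6/C7 diastereomer mixture) | CC1(C)O[C@H]([C@H](O1)C(=O)C(C)C(O)CC[C@H](C)CC(=O)OCC[Si](C)(C)C)C(C)(C)/C=C/C=C/C | intermediate
17 | 6-O-methanesulfonate of 16 | CC1(C)O[C@H]([C@H](O1)C(=O)C(C)C(OS(C)(=O)=O)CC[C@H](C)CC(=O)OCC[Si](C)(C)C)C(C)(C)/C=C/C=C/C | intermediate
18 | 2-(trimethylsilyl)ethyl (3S,6E)-8-[(4S,5S)-2,2-dimethyl-5-[(3E,5E)-2-methylhepta-3,5-dien-2-yl]-1,3-dioxolan-4-yl]-3,7-dimethyl-8-oxooct-6-enoate | CC1(C)O[C@H]([C@H](O1)C(=O)/C(C)=C/CC[C@H](C)CC(=O)OCC[Si](C)(C)C)C(C)(C)/C=C/C=C/C | intermediate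
19 | 2-(trimethylsilyl)ethyl (13S)-2α,3α-(isopropylidenedioxy)-1-oxo-5β-labd-6-en-15-oate (8α-methyl, 9α-H, 10β-methyl) | CC1(C)O[C@@H]2[C@H](O1)C(=O)[C@@]3(C)[C@H](C=C[C@@H](C)[C@@H]3CC[C@H](C)CC(=O)OCC[Si](C)(C)C)C2(C)C | intermediate
20 | 2-(trimethylsilyl)ethyl (13S)-1-hydroxy-2α,3α-(isopropylidenedioxy)-5β-labd-6-en-15-oate (C1 configuration unspecified) | CC1(C)O[C@@H]2[C@H](O1)C(O)[C@@]3(C)[C@H](C=C[C@@H](C)[C@@H]3CC[C@H](C)CC(=O)OCC[Si](C)(C)C)C2(C)C | intermediate
21 | sodium O-C1 dithiocarbonate (xanthate salt) of 20 | [Na+].CC1(C)O[C@@H]2[C@H](O1)C(OC(=S)[S-])[C@@]3(C)[C@H](C=C[C@@H](C)[C@@H]3CC[C@H](C)CC(=O)OCC[Si](C)(C)C)C2(C)C | intermediate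
22 | O-C1 S-methyl dithiocarbonate (xanthate) of 20 | CC1(C)O[C@@H]2[C@H](O1)C(OC(=S)SC)[C@@]3(C)[C@H](C=C[C@@H](C)[C@@H]3CC[C@H](C)CC(=O)OCC[Si](C)(C)C)C2(C)C | intermediate
23 | 2-(trimethylsilyl)ethyl (13S)-2α,3α-(isopropylidenedioxy)-5β-labd-6-en-15-oate | CC1(C)O[C@@H]2[C@H](O1)C[C@@]3(C)[C@H](C=C[C@@H](C)[C@@H]3CC[C@H](C)CC(=O)OCC[Si](C)(C)C)C2(C)C | intermediate
24 | 2-(trimethylsilyl)ethyl (13S)-2α,3α-(isopropylidenedioxy)-5β-labd-7-en-15-oate | CC1(C)O[C@@H]2[C@H](O1)C[C@@]3(C)[C@H](CC=C(C)[C@@H]3CC[C@H](C)CC(=O)OCC[Si](C)(C)C)C2(C)C | intermediate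
25 | 2-(trimethylsilyl)ethyl (13S)-2α,3α-dihydroxy-5β-labd-7-en-15-oate | O[C@@H]1[C@H](O)C[C@@]2(C)[C@H](CC=C(C)[C@@H]2CC[C@H](C)CC(=O)OCC[Si](C)(C)C)C1(C)C | intermediate
26 | 2,3-O-dibutylstannylene acetal of 25 | CCCC[Sn]1(CCCC)O[C@@H]2[C@H](O1)C[C@@]3(C)[C@H](CC=C(C)[C@@H]3CC[C@H](C)CC(=O)OCC[Si](C)(C)C)C2(C)C | intermediate
27 | 2-(trimethylsilyl)ethyl (13S)-3α-hydroxy-2α-(4-methoxybenzyloxy)-5β-labd-7-en-15-oate | O[C@@H]1[C@H](OCc3ccc(OC)cc3)C[C@@]2(C)[C@H](CC=C(C)[C@@H]2CC[C@H](C)CC(=O)OCC[Si](C)(C)C)C1(C)C | intermediate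
28 | (S)-2-hydroxy-2-methylbutanoic acid | CC[C@](C)(O)C(=O)O | starting material
29 | triethylsilyl (2S)-2-methyl-2-(triethylsilyloxy)butanoate | CC[C@](C)(O[Si](CC)(CC)CC)C(=O)O[Si](CC)(CC)CC | intermediate
30 | (2S)-2-methyl-2-(triethylsilyloxy)butanoyl chloride | CC[C@](C)(O[Si](CC)(CC)CC)C(Cl)=O | intermediate
31 | sodium C3 alkoxide of 27 | [Na+].[O-][C@@H]1[C@H](OCc3ccc(OC)cc3)C[C@@]2(C)[C@H](CC=C(C)[C@@H]2CC[C@H](C)CC(=O)OCC[Si](C)(C)C)C1(C)C | intermediate
32 | 2-(trimethylsilyl)ethyl (13S)-2α-(4-methoxybenzyloxy)-3α-[(2S)-2-methyl-2-(triethylsilyloxy)butanoyloxy]-5β-labd-7-en-15-oate | CC[C@](C)(O[Si](CC)(CC)CC)C(=O)O[C@@H]1[C@H](OCc3ccc(OC)cc3)C[C@@]2(C)[C@H](CC=C(C)[C@@H]2CC[C@H](C)CC(=O)OCC[Si](C)(C)C)C1(C)C | intermediate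
33 | (13S)-3α-[(2S)-2-hydroxy-2-methylbutanoyloxy]-2α-(4-methoxybenzyloxy)-5β-labd-7-en-15-oic acid | CC[C@](C)(O)C(=O)O[C@@H]1[C@H](OCc3ccc(OC)cc3)C[C@@]2(C)[C@H](CC=C(C)[C@@H]2CC[C@H](C)CC(=O)O)C1(C)C | intermediate
34 | (13S)-2α-hydroxy-3α-[(2S)-2-hydroxy-2-methylbutanoyloxy]-5β-labd-7-en-15-oic acid (2R,3S,5S,9S,10R,13S; CNP0305549.1) | CC[C@](C)(O)C(=O)O[C@@H]1[C@H](O)C[C@@]2(C)[C@H](CC=C(C)[C@@H]2CC[C@H](C)CC(=O)O)C1(C)C | target

**Step count**

Total: 20 steps. Longest linear sequence: 17 steps (steps 1–5, 8–16, 18–20).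

**Steps most likely to fail, with fallbacks**

1. Step 14 (alkene shift). The double bond may migrate the wrong way (toward C5=C6), move on into the tetrasubstituted C8=C9 position, or stall at partial conversion. The fallback sets out from 23 and fixes the position through a C7 oxygen. Hydroboration–oxidation (BH3·SMe2, THF; then NaBO3·4H2O) should place boron at C7, the alkene carbon remote from the doubly neopentyl C5, and give the C7 alcohol F1. Dess–Martin oxidation gives the C7 ketone F2. Triflation under equilibrating conditions toward the more substituted enol (Tf2O, 2,6-di-tert-butyl-4-methylpyridine, CH2Cl2) gives the C7–C8 enol triflate F3. Palladium-catalysed formate reduction (Pd(OAc)2, PPh3, Bu3N, HCO2H, DMF, 60 °C) then comes back to the route at 24.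

2. Step 10 (cycloaddition). Exo closure to the trans-fused adduct may compete, addition may occur on the wrong face of the dienophile, or the Lewis acid may open the acetonide. The fallback sets out from 18 and replaces substrate control through the dioxolane by catalyst control through a metal chelate. Mild acid hydrolysis (AcOH–H2O–THF) gives the α'-hydroxy enone diol F4. This is cyclised with Cu(OTf)2 and a chiral bis(oxazoline) ligand (2,2'-isopropylidenebis(4-tert-butyl-2-oxazoline), enantiomer chosen by a matched/mismatched test) chelated between the C1 carbonyl and the C2 hydroxyl, to give the cis-fused diol ketone F5. Re-acetonation (2,2-dimethoxypropane, PPTS) comes back to the route at 19.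

3. Step 18 (C3 acylation). Acyl transfer to the axial, neopentyl C3 alkoxide from a bulky α-silyloxy acid chloride may be too slow, so that the acid chloride decomposes first. The fallback sets out from 27 (with 28) and brings in the acyl group as a tied-back cyclic donor without a protecting group on the tertiary alcohol. Acid 28 is condensed with 2,2-dimethoxypropane (PPTS) to the dioxolanone F6. The potassium alkoxide of 27 (KN(SiMe3)2, THF) opens F6 at its only carbonyl with loss of acetone to give the hydroxy ester F7. Bu4NF then cleaves the silylethyl ester and comes back to the route at 33.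

**Further compounds**

F1 | step 14 | 2-(trimethylsilyl)ethyl (13S)-7-hydroxy-2α,3α-(isopropylidenedioxy)-5β-labdan-15-oate (8α-methyl, C7 configuration unspecified) | CC1(C)O[C@@H]2[C@H](O1)C[C@@]3(C)[C@H](CC(O)[C@@H](C)[C@@H]3CC[C@H](C)CC(=O)OCC[Si](C)(C)C)C2(C)C
F2 | step 14 | 2-(trimethylsilyl)ethyl (13S)-2α,3α-(isopropylidenedioxy)-7-oxo-5β-labdan-15-oate (C8 epimerisable) | CC1(C)O[C@@H]2[C@H](O1)C[C@@]3(C)[C@H](CC(=O)C(C)[C@@H]3CC[C@H](C)CC(=O)OCC[Si](C)(C)C)C2(C)C
F3 | step 14 | 2-(trimethylsilyl)ethyl (13S)-2α,3α-(isopropylidenedioxy)-7-(trifluoromethanesulfonyloxy)-5β-labd-7-en-15-oate | CC1(C)O[C@@H]2[C@H](O1)C[C@@]3(C)[C@H](CC(OS(=O)(=O)C(F)(F)F)=C(C)[C@@H]3CC[C@H](C)CC(=O)OCC[Si](C)(C)C)C2(C)C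
F4 | step 10 | 2-(trimethylsilyl)ethyl (3S,6E,9S,10S,12E,14E)-9,10-dihydroxy-3,7,11,11-tetramethyl-8-oxohexadeca-6,12,14-trienoate | O[C@H]([C@H](O)C(=O)/C(C)=C/CC[C@H](C)CC(=O)OCC[Si](C)(C)C)C(C)(C)/C=C/C=C/C
F5 | step 10 | 2-(trimethylsilyl)ethyl (13S)-2α,3α-dihydroxy-1-oxo-5β-labd-6-en-15-oate (8α-methyl, 9α-H, 10β-methyl) | O[C@@H]1[C@H](O)C(=O)[C@@]2(C)[C@H](C=C[C@@H](C)[C@@H]2CC[C@H](C)CC(=O)OCC[Si](C)(C)C)C1(C)C
F6 | step 18 | (5S)-5-ethyl-2,2,5-trimethyl-1,3-dioxolan-4-one | CC[C@]1(C)OC(C)(C)OC1=O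
F7 | step 18 | 2-(trimethylsilyl)ethyl (13S)-3α-[(2S)-2-hydroxy-2-methylbutanoyloxy]-2α-(4-methoxybenzyloxy)-5β-labd-7-en-15-oate | CC[C@](C)(O)C(=O)O[C@@H]1[C@H](OCc3ccc(OC)cc3)C[C@@]2(C)[C@H](CC=C(C)[C@@H]2CC[C@H](C)CC(=O)OCC[Si](C)(C)C)C1(C)C
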